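The numbers in the tables were computed for substances that don't exist, noise included.

How much Q does the flask hold at 50 min, and which charge of X leaves most?

| setting | beta | alpha | flask |
|---|---|---|---|
| J | 0.050 M | 0.050 M | 0.050 M |
| X | 1.5 equiv | 6 equiv | 3.00 equiv |
| L | 5 mM | 5 mM | 5.00 mM |
| remark | run made earlier | run made earlier |  |
| time |  |  | 50 min |

| run | time / min | Q / % | G / % |
|---|---|---|---|
| beta | 12.0 | 44.4 | 9.1 |
| beta | 25.0 | 60.9 | 11.1 |
| beta | 40.0 | 69.2 | 10.2 |
| beta | 50.0 | 73.9 | 13.3 |
| alpha | 4.00 | 36.8 | 35.3 |
| alpha | 10.0 | 40.8 | 51.3 |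
| alpha | 20.0 | 41.5 | 54.9 |
| alpha | 50.0 | 42.0 | 53.9 |

(scatter of a reading: 1 percentage point)

- steps under discussion: J + X -> Q; Q + L -> D; X + Q <-> G

- equivalents of X to J, everything else as given, that leave most Q at 50 min
- the amount of Q then, in percent of the J charged
- the amount of Q with the amounts as given

Late in the alpha run, G/Q reads 1.32 at 20.0 min and 1.28 at 50.0 min, so I treat X + Q <-> G as an equilibrium: [G]/[Q] = K[X], and Q holds a share 1/(1 + K[X]) of Q plus G. Free X at the last alpha reading, taking J as consumed, is the charge less one X per J charged, whether it now stands in Q, G or D, and one more per G, 0.223 M. So the partition constant K, the ratio [G]/([Q][X]), reads 5.75 M⁻¹.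

In the flask, once J is consumed, free X is the charge less one X per J and one more per G. With K, and neglecting D here, that balance is a quadratic whose root is 0.0837 M. I expect this to be about the lowest [X] of the flask's run, so I take J's decay as pseudo-first-order at that [X], with [J] over its charge near exp(-k[X]t), an estimate on the high side. The first alpha reading leaves 27.9% of J at 4.00 min, and with the mean [X] up to then k reads 1.17 M⁻¹ min⁻¹. So I put J in the flask near 0.751%. Alpha's Q and G fall short of the charge by 4.10%, a reading I book as D and carry over to the flask as a rough figure. My reckoning for Q in the flask is then 64.2%.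

Beta shows the other side: at 1.5 equiv, Q reads 73.9% and 12.8% is missing, more than in alpha. Beta's last G/Q of 0.180 lies below alpha's, and I read beta's gap as unreacted J plus D, so I put the best charge a little above beta's, with Q near that reading.

The forecast gives 64% as charged and 74.5% at 1.6 equiv: “The optimum is broad”.

The flask gives 64.9%, and the best charge is 1.72 equiv, with 75.2%.

    J + X → Q (k = 1.16 M⁻¹ min⁻¹)
    Q + L → D (k = 0.255 M⁻¹ min⁻¹)
    X + Q ⇌ G (K = 5.77 M⁻¹, k = 2.09 M⁻¹ min⁻¹)

At 50.0 min the flask holds 3.00% of D, and the half-life of Q by the step with L taken by itself, with L as charged, 9.1 h, is long against 50 min. The neighbour with 12.0 equiv of X keeps 85.5% of it free, 0.513 M, so K[X] comes to 2.95, and that flask holds G at 73.7% against Q at 24.9%.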